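**Plan**

1. Retrosynthesis: the 8-O-acyl group and the free C12 acid are released last from a trans-fused C12→O8 γ-lactone. Ring B is then cut at C1–C10, and the chain at C6–C7 (conjugate addition) and C8–C9 (propargylation of a four-carbon aldehyde ester).
2. Enabling feature: in ring A, C1 is the δ-carbon of the C15 carbonyl (C15–C4=C5–C6–C1). A ring-A 2,4-dienoate C15(=O)–C4=C5–C6=C1 therefore makes C1 the acceptor and leaves the target's C4=C5/C15 unit after closure; C10=C14H2 is a terminal alkyne plus one hydrogen.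
3. Forward: ring A (from 3-bromocyclohexenone) is joined to the C7–C14 chain, the lactone closes and C15 is added as an ester by carbonylation. Ring B then closes by a stannyl-radical 6-endo cyclisation of C10 onto C1, followed by reduction, α-methylenation, lactone opening, acylation and one acid deprotection.
4. Stereochemistry: C8 from a catalytic asymmetric propargylation; C7 by anti conjugate addition next to C8; C1 from the trans lactone, which fixes the face of ring closure; C6 by axial protonation and equilibration of the enoate (trans ring fusion); C3' from the chiral pool.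

Key step: step 7

Remark: positions follow cadinane numbering (C1/C6 ring fusion, C4=C5 with C15 on C4, C7 carrying C11(C12)(C13), C8 oxygenated, C10=C14, primed numbers for the acyl side chain); the MeO-BIBOP enantiomer in step 2 is assumed to be the one that gives the 4R carbinol.

**Step 1**
Reactants: 1 3-bromocyclohex-2-en-1-one
Product: 2 7-bromo-1,4-dioxaspiro[4.5]dec-6-ene
Conditions: (Me3SiOCH2)2, Me3SiOTf (cat.), CH2Cl2, −78 → −20 °C
Reagents that add atoms: 1,2-bis(trimethylsilyloxy)ethane, C[Si](C)(C)OCCO[Si](C)(C)C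
Why: Silyl-triflate-catalysed ketalisation with the bis-silyl glycol ether at low temperature should protect the enone without moving the C=C, giving the masked 3-oxocyclohexenyl nucleophile.

**Step 2**
Reactants: 3 ethyl (2E)-4-oxobut-2-enoate; 4 trimethyl[3-(4,4,5,5-tetramethyl-1,3,2-dioxaborolan-2-yl)prop-1-yn-1-yl]silane
Product: 5 ethyl (2E,4R)-4-hydroxy-7-(trimethylsilyl)hept-2-en-6-ynoate
Conditions: Cu(O2CiPr)2 (7 mol%), LiOtBu (10 mol%), MeO-BIBOP, THF, −60 °C; aq. NH4Cl
Reagents that add atoms: none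
Why: Copper-catalysed asymmetric propargylation of an aldehyde with a silyl propargyl boronate (allenyl copper, SE2', closed transition state) should add 1,2 to the aldehyde in preference to the enoate, and the chiral bisphosphine sets C8 (4R).

**Step 3**
Reactants: 5 ethyl (2E,4R)-4-hydroxy-7-(trimethylsilyl)hept-2-en-6-ynoate
Product: 6 ethyl (2E,4R)-4-[(tert-butyldimethylsilyl)oxy]-7-(trimethylsilyl)hept-2-en-6-ynoate
Conditions: TBSCl, imidazole, DMF, 0 °C → rt
Reagents that add atoms: tert-butyldimethylsilyl chloride, CC(C)(C)[Si](C)(C)Cl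
Why: Standard silylation of a secondary alcohol; the γ-silyloxy group is the directing element for step 4.

**Step 4**
Reactants: 2 7-bromo-1,4-dioxaspiro[4.5]dec-6-ene; 6 ethyl (2E,4R)-4-[(tert-butyldimethylsilyl)oxy]-7-(trimethylsilyl)hept-2-en-6-ynoate
Product: 9 (4R,5R)-4-(3-oxocyclohex-1-en-1-yl)-5-[3-(trimethylsilyl)prop-2-yn-1-yl]oxolan-2-one (trans lactone), via magnesium reagent 7 (not isolated), via conjugate adduct 8 (not isolated)
Conditions: 2, Mg, LiCl, THF, rt; then CuBr·SMe2 (10 mol%), Me3SiCl, 6, THF, −78 → −40 °C; then 2 M aq. HCl, THF, rt → 40 °C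
Reagents that add atoms: water, O
Why: Copper-catalysed conjugate addition of the alkenyl Grignard reagent with Me3SiCl to an (E)-γ-silyloxy enoate should go anti to the γ-oxygen (Felkin-type, C–O bond perpendicular to the enoate) and set C7; aqueous acid then cleaves ketal and silyl ether, and the γ-hydroxy ester lactonises with retention at C8 to the trans lactone.

**Step 5**
Reactants: 9 (4R,5R)-4-(3-oxocyclohex-1-en-1-yl)-5-[3-(trimethylsilyl)prop-2-yn-1-yl]oxolan-2-one
Product: 10 3-{(2R,3R)-5-oxo-2-[3-(trimethylsilyl)prop-2-yn-1-yl]oxolan-3-yl}cyclohexa-1,3-dien-1-yl trifluoromethanesulfonate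
Conditions: Tf2O, 2,6-di-tert-butyl-4-methylpyridine, CH2Cl2, 0 °C → rt
Reagents that add atoms: trifluoromethanesulfonic anhydride, O=S(=O)(OS(=O)(=O)C(F)(F)F)C(F)(F)F
Why: O-triflation of the enone with a hindered pyridine should give the linear dienyl triflate C4(OTf)=C5–C6=C1 by loss of the ring γ-proton at C1, as with steroidal 4-en-3-ones; the exocyclic alternative would need a tetrasubstituted alkene at C7.

**Step 6**
Reactants: 10 3-{(2R,3R)-5-oxo-2-[3-(trimethylsilyl)prop-2-yn-1-yl]oxolan-3-yl}cyclohexa-1,3-dien-1-yl trifluoromethanesulfonate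
Product: 12 methyl 3-[(2R,3R)-5-oxo-2-(prop-2-yn-1-yl)oxolan-3-yl]cyclohexa-1,3-diene-1-carboxylate, via silylalkyne dienoate 11 (not isolated)
Conditions: Pd(OAc)2 (5 mol%), PPh3, CO (1 atm), Et3N, MeOH/DMF, 50 °C; then K2CO3 (0.2 equiv), MeOH, 0 °C
Reagents that add atoms: carbon monoxide, [C-]#[O+]; methanol, CO
Why: Palladium-catalysed alkoxycarbonylation of an enol triflate (oxidative addition, CO insertion, methanolysis) installs C15 as the methyl 2,4-dienoate, and carbonate in methanol then removes the alkynyl silyl group.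

**Step 7**
Reactants: 12 methyl 3-[(2R,3R)-5-oxo-2-(prop-2-yn-1-yl)oxolan-3-yl]cyclohexa-1,3-diene-1-carboxylate
Product: 15 methyl (1S,6S,7R,8R)-cadina-4,10(14)-dien-12,8-olid-15-oate, via vinylstannane 13 (not isolated), via crude ester 14 (not isolated)
Conditions: Bu3SnH (syringe pump), AIBN, PhH (0.005 M), 80 °C; then TsOH·H2O, CH2Cl2, rt; then DBU, PhMe, 60 °C
Reagents that add atoms: none
Why: Bu3Sn• adds to the terminal alkyne carbon C14 and the resulting C10 vinyl radical attacks C1, the δ-terminus of the ring-A dienoate, giving a radical delocalised over C6, C4 and the ester that takes H from Bu3SnH; acid then replaces tin on C14 by H and DBU moves the C=C into conjugation (C4=C5) while C6 is protonated. The closest known type is the vinyl-radical enyne cyclisation triggered by stannyl radical addition to an alkyne, used here as a radical 1,6-addition to a 2,4-dienoate. Ring B closes in the 6-endo-trig mode across C1=C6, and a 5-exo adduct at C6 would reach the same radical by 3-exo closure and reopening. C1 is controlled by the trans lactone, which holds C11 and O8 pseudo-equatorial so that the C8–C9–C10 arm can reach C1 only over the diene face that places H1 syn to H7 in a chair-like transition state. C6 is set by axial protonation of the dienolate anti to H1 and H7, which is also the thermodynamically preferred trans ring fusion. The step needs δ- over β-attack (C1 rather than C5), which is secured because radicals add to the terminus of a 1,3-diene and only attack at C1 gives the allyl- and ester-stabilised radical; high dilution and slow tin hydride addition should keep the vinyl radical from being reduced before it cyclises.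

**Step 8**
Reactants: 15 methyl (1S,6S,7R,8R)-cadina-4,10(14)-dien-12,8-olid-15-oate
Product: 16 (1S,6S,7R,8R)-8,12-epoxycadina-4,10(14)-diene-12,15-diol (lactol; both anomers)
Conditions: iBu2AlH (3.5 equiv), CH2Cl2, −78 °C; aq. potassium sodium tartrate
Reagents that add atoms: none
Why: iBu2AlH should reduce the conjugated methyl ester 1,2 to the allylic alcohol and stop at the lactol for the lactone at −78 °C; C6 is no longer epimerisable once the ester is gone.

**Step 9**
Reactants: 16 (1S,6S,7R,8R)-8,12-epoxycadina-4,10(14)-diene-12,15-diol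
Product: 17 (1S,6S,7R,8R)-15-[(tert-butyldimethylsilyl)oxy]-8,12-epoxycadina-4,10(14)-dien-12-ol
Conditions: TBSCl (1.05 equiv), imidazole, CH2Cl2, 0 °C
Reagents that add atoms: tert-butyldimethylsilyl chloride, CC(C)(C)[Si](C)(C)Cl
Why: The primary allylic alcohol should be silylated much faster than the hindered hemiacetal hydroxyl.

**Step 10**
Reactants: 17 (1S,6S,7R,8R)-15-[(tert-butyldimethylsilyl)oxy]-8,12-epoxycadina-4,10(14)-dien-12-ol
Product: 18 (1S,6S,7R,8R)-15-[(tert-butyldimethylsilyl)oxy]cadina-4,10(14)-dien-12,8-olide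
Conditions: nPr4N[RuO4] (5 mol%), N-methylmorpholine N-oxide, CH2Cl2, rt
Reagents that add atoms: none
Why: Ley–Griffith oxidation of a lactol to the lactone leaves the alkenes and the silyl ether untouched.

**Step 11**
Reactants: 18 (1S,6S,7R,8R)-15-[(tert-butyldimethylsilyl)oxy]cadina-4,10(14)-dien-12,8-olide
Product: 21 (1S,6S,7S,8R)-15-[(tert-butyldimethylsilyl)oxy]cadina-4,10(14),11(13)-trien-12,8-olide, via Mannich base 19 (not isolated), via ammonium iodide 20 (not isolated)
Conditions: LiN(iPr)2, THF, −78 °C; Me2N=CH2 I, −78 → 0 °C; then MeI, MeOH, rt; then aq. NaHCO3, CH2Cl2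
Reagents that add atoms: dimethylmethyleneammonium iodide (Eschenmoser salt), C=[N+](C)C.[I-]
Why: Mannich reaction of the lactone enolate, N-methylation and base-induced elimination is the standard α-methylenation of γ-butyrolactones; C11 is the only enolisable position.

**Step 12**
Reactants: 21 (1S,6S,7S,8R)-15-[(tert-butyldimethylsilyl)oxy]cadina-4,10(14),11(13)-trien-12,8-olide
Product: 23 methoxymethyl (1S,6S,7S,8R)-15-[(tert-butyldimethylsilyl)oxy]-8-hydroxycadina-4,10(14),11(13)-trien-12-oate, via lithium carboxylate 22 (not isolated)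
Conditions: LiOH (1.1 equiv), THF/H2O, 0 °C; evaporate; then MeOCH2Cl, DMF, 0 °C
Reagents that add atoms: lithium hydroxide, [Li+].[OH-]; chloromethyl methyl ether, COCCl
Why: Saponification (acyl–oxygen cleavage, C8 retained) gives the hydroxy carboxylate, whose O-alkylation should be much faster than alkylation of the neutral secondary alcohol; the acetal ester blocks relactonisation and is acid-labile.

**Step 13**
Reactants: 24 methyl [(4S)-2,2-dimethyl-1,3-dioxolan-4-yl]acetate
Product: 27 methyl 2-[(4S)-2,2-dimethyl-1,3-dioxolan-4-yl]prop-2-enoate, via Mannich base 25 (not isolated), via ammonium iodide 26 (not isolated)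
Conditions: LiN(iPr)2, THF, −78 °C; Me2N=CH2 I, −78 → 0 °C; then MeI, MeOH, rt; then aq. NaHCO3, CH2Cl2
Reagents that add atoms: dimethylmethyleneammonium iodide (Eschenmoser salt), C=[N+](C)C.[I-]
Why: The ester enolate is stable to β-alkoxide loss at −78 °C, and Mannich reaction followed by quaternisation and elimination gives the acrylate without touching the chiral-pool stereocentre (C3').

**Step 14**
Reactants: 27 methyl 2-[(4S)-2,2-dimethyl-1,3-dioxolan-4-yl]prop-2-enoate
Product: 28 2-[(4S)-2,2-dimethyl-1,3-dioxolan-4-yl]prop-2-enoic acid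
Conditions: LiOH, THF/H2O, 0 °C; 1 M HCl to pH 4
Reagents that add atoms: lithium hydroxide, [Li+].[OH-]
Why: Ester saponification; the acetonide survives base and work-up at pH 4.

**Step 15**
Reactants: 23 methoxymethyl (1S,6S,7S,8R)-15-[(tert-butyldimethylsilyl)oxy]-8-hydroxycadina-4,10(14),11(13)-trien-12-oate; 28 2-[(4S)-2,2-dimethyl-1,3-dioxolan-4-yl]prop-2-enoic acid
Product: 29 methoxymethyl (1S,6S,7S,8R)-15-[(tert-butyldimethylsilyl)oxy]-8-({2-[(4S)-2,2-dimethyl-1,3-dioxolan-4-yl]prop-2-enoyl}oxy)cadina-4,10(14),11(13)-trien-12-oate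
Conditions: DCC, DMAP, CH2Cl2, 0 °C → rt
Reagents that add atoms: none
Why: Steglich esterification of the equatorial secondary C8 alcohol; no stereocentre is involved.

**Step 16**
Reactants: 29 methoxymethyl (1S,6S,7S,8R)-15-[(tert-butyldimethylsilyl)oxy]-8-({2-[(4S)-2,2-dimethyl-1,3-dioxolan-4-yl]prop-2-enoyl}oxy)cadina-4,10(14),11(13)-trien-12-oate
Product: 30 (1S,6S,7S,8R)-8-{[(3S)-3,4-dihydroxy-2-methylidenebutanoyl]oxy}-15-hydroxycadina-4,10(14),11(13)-trien-12-oic acid (target)
Conditions: 1 M aq. HCl/THF (1:3), rt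
Reagents that add atoms: none
Why: Dilute aqueous acid should hydrolyse the acetal ester, the primary silyl ether and the acetonide in one operation; acid is chosen because the 4'-hydroxyl of the side chain lactonises onto its own ester under basic conditions.

**Compound list**

1 | 3-bromocyclohex-2-en-1-one | O=C1C=C(Br)CCC1 | starting material
2 | 7-bromo-1,4-dioxaspiro[4.5]dec-6-ene | BrC1=CC2(CCC1)OCCO2 | intermediate
3 | ethyl (2E)-4-oxobut-2-enoate | CCOC(=O)/C=C/C=O | starting material
4 | trimethyl[3-(4,4,5,5-tetramethyl-1,3,2-dioxaborolan-2-yl)prop-1-yn-1-yl]silane | C[Si](C)(C)C#CCB1OC(C)(C)C(C)(C)O1 | starting material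
5 | ethyl (2E,4R)-4-hydroxy-7-(trimethylsilyl)hept-2-en-6-ynoate | CCOC(=O)/C=C/[C@H](O)CC#C[Si](C)(C)C | intermediate
6 | ethyl (2E,4R)-4-[(tert-butyldimethylsilyl)oxy]-7-(trimethylsilyl)hept-2-en-6-ynoate | CCOC(=O)/C=C/[C@H](O[Si](C)(C)C(C)(C)C)CC#C[Si](C)(C)C | intermediate
7 | bromo(1,4-dioxaspiro[4.5]dec-6-en-7-yl)magnesium (not isolated) | Br[Mg]C1=CC2(CCC1)OCCO2 | intermediate
8 | ethyl (3R,4R)-4-[(tert-butyldimethylsilyl)oxy]-3-(1,4-dioxaspiro[4.5]dec-6-en-7-yl)-7-(trimethylsilyl)hept-6-ynoate (not isolated) | CCOC(=O)C[C@H](C1=CC2(CCC1)OCCO2)[C@H](O[Si](C)(C)C(C)(C)C)CC#C[Si](C)(C)C | intermediate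
9 | (4R,5R)-4-(3-oxocyclohex-1-en-1-yl)-5-[3-(trimethylsilyl)prop-2-yn-1-yl]oxolan-2-one | C[Si](C)(C)C#CC[C@H]1OC(=O)C[C@@H]1C1=CC(=O)CCC1 | intermediate
10 | 3-{(2R,3R)-5-oxo-2-[3-(trimethylsilyl)prop-2-yn-1-yl]oxolan-3-yl}cyclohexa-1,3-dien-1-yl trifluoromethanesulfonate | C[Si](C)(C)C#CC[C@H]1OC(=O)C[C@@H]1C1=CCCC(OS(=O)(=O)C(F)(F)F)=C1 | intermediate
11 | methyl 3-{(2R,3R)-5-oxo-2-[3-(trimethylsilyl)prop-2-yn-1-yl]oxolan-3-yl}cyclohexa-1,3-diene-1-carboxylate (not isolated) | C[Si](C)(C)C#CC[C@H]1OC(=O)C[C@@H]1C1=CCCC(C(=O)OC)=C1 | intermediate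
12 | methyl 3-[(2R,3R)-5-oxo-2-(prop-2-yn-1-yl)oxolan-3-yl]cyclohexa-1,3-diene-1-carboxylate | C#CC[C@H]1OC(=O)C[C@@H]1C1=CCCC(C(=O)OC)=C1 | intermediate
13 | 14-(tributylstannyl) cyclisation product (not isolated; C6 epimers and C4=C5/C5=C6 isomers, drawn as the conjugated ester with C6 undefined) | COC(=O)C1=CC2[C@H](CC1)C(=C[Sn](CCCC)(CCCC)CCCC)C[C@H]3OC(=O)C[C@H]23 | intermediate
14 | destannylated ester before equilibration (not isolated; C6 undefined) | COC(=O)C1=CC2[C@H](CC1)C(=C)C[C@H]3OC(=O)C[C@H]23 | intermediate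
15 | methyl (1S,6S,7R,8R)-cadina-4,10(14)-dien-12,8-olid-15-oate (trans-fused decalin, trans-fused lactone, H1 syn to H7) | COC(=O)C1=C[C@H]2[C@H](CC1)C(=C)C[C@H]3OC(=O)C[C@H]23 | intermediate
16 | (1S,6S,7R,8R)-8,12-epoxycadina-4,10(14)-diene-12,15-diol (lactol, C12 anomers) | OCC1=C[C@H]2[C@H](CC1)C(=C)C[C@H]3OC(O)C[C@H]23 | intermediate
17 | (1S,6S,7R,8R)-15-[(tert-butyldimethylsilyl)oxy]-8,12-epoxycadina-4,10(14)-dien-12-ol (C12 anomers) | CC(C)(C)[Si](C)(C)OCC1=C[C@H]2[C@H](CC1)C(=C)C[C@H]3OC(O)C[C@H]23 | intermediate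
18 | (1S,6S,7R,8R)-15-[(tert-butyldimethylsilyl)oxy]cadina-4,10(14)-dien-12,8-olide | CC(C)(C)[Si](C)(C)OCC1=C[C@H]2[C@H](CC1)C(=C)C[C@H]3OC(=O)C[C@H]23 | intermediate
19 | 13-(dimethylamino) derivative of 18 (not isolated; C11 undefined) | CC(C)(C)[Si](C)(C)OCC1=C[C@H]2[C@H](CC1)C(=C)C[C@H]3OC(=O)C(CN(C)C)[C@H]23 | intermediate
20 | 13-(trimethylammonio) derivative of 18, iodide (not isolated; C11 undefined) | CC(C)(C)[Si](C)(C)OCC1=C[C@H]2[C@H](CC1)C(=C)C[C@H]3OC(=O)C(C[N+](C)(C)C)[C@H]23.[I-] | intermediate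
21 | (1S,6S,7S,8R)-15-[(tert-butyldimethylsilyl)oxy]cadina-4,10(14),11(13)-trien-12,8-olide | CC(C)(C)[Si](C)(C)OCC1=C[C@H]2[C@H](CC1)C(=C)C[C@H]3OC(=O)C(=C)[C@H]23 | intermediate
22 | lithium (1S,6S,7S,8R)-15-[(tert-butyldimethylsilyl)oxy]-8-hydroxycadina-4,10(14),11(13)-trien-12-oate (not isolated) | [Li+].[O-]C(=O)C(=C)[C@@H]1[C@H]2C=C(CO[Si](C)(C)C(C)(C)C)CC[C@@H]2C(=C)C[C@H]1O | intermediate
23 | methoxymethyl (1S,6S,7S,8R)-15-[(tert-butyldimethylsilyl)oxy]-8-hydroxycadina-4,10(14),11(13)-trien-12-oate | COCOC(=O)C(=C)[C@@H]1[C@H]2C=C(CO[Si](C)(C)C(C)(C)C)CC[C@@H]2C(=C)C[C@H]1O | intermediate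
24 | methyl [(4S)-2,2-dimethyl-1,3-dioxolan-4-yl]acetate | COC(=O)C[C@H]1COC(C)(C)O1 | starting material
25 | methyl 3-(dimethylamino)-2-[(4S)-2,2-dimethyl-1,3-dioxolan-4-yl]propanoate (not isolated; C2 undefined) | COC(=O)C(CN(C)C)[C@H]1COC(C)(C)O1 | intermediate
26 | trimethylammonium iodide of 25 (not isolated) | COC(=O)C(C[N+](C)(C)C)[C@H]1COC(C)(C)O1.[I-] | intermediate
27 | methyl 2-[(4S)-2,2-dimethyl-1,3-dioxolan-4-yl]prop-2-enoate | COC(=O)C(=C)[C@H]1COC(C)(C)O1 | intermediate
28 | 2-[(4S)-2,2-dimethyl-1,3-dioxolan-4-yl]prop-2-enoic acid | OC(=O)C(=C)[C@H]1COC(C)(C)O1 | intermediate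
29 | methoxymethyl (1S,6S,7S,8R)-15-[(tert-butyldimethylsilyl)oxy]-8-({2-[(4S)-2,2-dimethyl-1,3-dioxolan-4-yl]prop-2-enoyl}oxy)cadina-4,10(14),11(13)-trien-12-oate | COCOC(=O)C(=C)[C@@H]1[C@H]2C=C(CO[Si](C)(C)C(C)(C)C)CC[C@@H]2C(=C)C[C@H]1OC(=O)C(=C)[C@H]1COC(C)(C)O1 | intermediate
30 | (1S,6S,7S,8R)-8-{[(3S)-3,4-dihydroxy-2-methylidenebutanoyl]oxy}-15-hydroxycadina-4,10(14),11(13)-trien-12-oic acid | C=C(C(=O)O)[C@@H]1[C@H]2C=C(CO)CC[C@@H]2C(=C)C[C@H]1OC(=O)C(=C)[C@H](O)CO | target

**Step count and risks**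

Total step count: 16. Longest linear sequence: 13 (steps 2–12, 15, 16).

Steps most likely to fail:

1. Step 7. The C10 radical may attack C5 (β-carbon) instead of C1, be reduced before ring closure, or be lost by 1,5-hydrogen transfer from C11. The fallback sets out from 12 and uses a palladium hydride reductive enyne cyclisation (Pd2(dba)3·CHCl3, P(o-tol)3, AcOH, Et3SiH, PhH). H–Pd adds across the alkyne with palladium on C10, and carbopalladation of the diene can only take place at the terminus C1 because only that mode gives an η3-allyl palladium unit over C6–C5–C4. Hydride transfer from the silane should give the crude ester 14, and the DBU treatment of step 7 brings the route back at 15. No new compound is made.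

2. Step 5. Enolisation may go toward C7 (exocyclic dienyl triflate, erasing the C7 stereocentre) or give the cross-conjugated triflate. The fallback sets out from 5 and brings the dienoate in ready-made. Irradiation of 5 (300 nm, MeCN) should isomerise the enoate to the Z isomer, which lactonises to (5R)-5-[3-(trimethylsilyl)prop-2-yn-1-yl]furan-2(5H)-one F1. Commercial methyl 3-oxocyclohex-1-ene-1-carboxylate is enolised kinetically at the α'-carbon (LiN(SiMe3)2, PhNTf2, THF, −78 °C) to methyl 3-{[(trifluoromethyl)sulfonyl]oxy}cyclohexa-1,3-diene-1-carboxylate F2, and Miyaura borylation (B2pin2, PdCl2(dppf), KOAc, dioxane) gives the dienylboronate methyl 3-(4,4,5,5-tetramethyl-1,3,2-dioxaborolan-2-yl)cyclohexa-1,3-diene-1-carboxylate F3. Hayashi–Miyaura conjugate addition of F3 to F1 ([Rh(cod)OH]2, dioxane/H2O), anti to the C8 substituent of the butenolide, should give 11 directly, where the fallback rejoins the route.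

3. Step 12. Hydroxide may add in conjugate fashion to the methylene lactone, or the hydroxy carboxylate or its ester may reclose to the lactone (also during step 15). The fallback sets out from 18 and avoids opening a methylene lactone. Aminolysis (MeNHOMe·HCl, AlMe3, CH2Cl2) gives the hydroxy Weinreb amide F4. Steglich esterification with 28 gives the 8-O-acyl Weinreb amide F5. Cp2Zr(H)Cl reduces the amide to the C12 aldehyde F6 in the presence of the ester. Mannich methylenation (Eschenmoser salt, Et3N, CH2Cl2) gives the 2-substituted acrolein F7. Pinnick oxidation (NaClO2, NaH2PO4, 2-methylbut-2-ene, tBuOH/H2O) gives the acid F8. 1 M aq. HCl/THF then removes the silyl ether and the acetonide, and the fallback rejoins the route at 30.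

**Further compounds**

F0 | step 7 | none | none
F1 | step 5 | (5R)-5-[3-(trimethylsilyl)prop-2-yn-1-yl]furan-2(5H)-one | C[Si](C)(C)C#CC[C@H]1OC(=O)C=C1
F2 | step 5 | methyl 3-{[(trifluoromethyl)sulfonyl]oxy}cyclohexa-1,3-diene-1-carboxylate | COC(=O)C1=CC(OS(=O)(=O)C(F)(F)F)=CCC1
F3 | step 5 | methyl 3-(4,4,5,5-tetramethyl-1,3,2-dioxaborolan-2-yl)cyclohexa-1,3-diene-1-carboxylate | COC(=O)C1=CC(B2OC(C)(C)C(C)(C)O2)=CCC1
F4 | step 12 | (1S,6S,7R,8R)-15-[(tert-butyldimethylsilyl)oxy]-8-hydroxy-N-methoxy-N-methylcadina-4,10(14)-dien-12-amide | CON(C)C(=O)C[C@@H]1[C@H]2C=C(CO[Si](C)(C)C(C)(C)C)CC[C@@H]2C(=C)C[C@H]1O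
F5 | step 12 | 8-O-{2-[(4S)-2,2-dimethyl-1,3-dioxolan-4-yl]prop-2-enoyl} ester of F4 | CON(C)C(=O)C[C@@H]1[C@H]2C=C(CO[Si](C)(C)C(C)(C)C)CC[C@@H]2C(=C)C[C@H]1OC(=O)C(=C)[C@H]1COC(C)(C)O1
F6 | step 12 | corresponding cadina-4,10(14)-dien-12-al (C11H2–CHO) | O=CC[C@@H]1[C@H]2C=C(CO[Si](C)(C)C(C)(C)C)CC[C@@H]2C(=C)C[C@H]1OC(=O)C(=C)[C@H]1COC(C)(C)O1
F7 | step 12 | corresponding cadina-4,10(14),11(13)-trien-12-al | O=CC(=C)[C@@H]1[C@H]2C=C(CO[Si](C)(C)C(C)(C)C)CC[C@@H]2C(=C)C[C@H]1OC(=O)C(=C)[C@H]1COC(C)(C)O1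
F8 | step 12 | (1S,6S,7S,8R)-15-[(tert-butyldimethylsilyl)oxy]-8-({2-[(4S)-2,2-dimethyl-1,3-dioxolan-4-yl]prop-2-enoyl}oxy)cadina-4,10(14),11(13)-trien-12-oic acid | OC(=O)C(=C)[C@@H]1[C@H]2C=C(CO[Si](C)(C)C(C)(C)C)CC[C@@H]2C(=C)C[C@H]1OC(=O)C(=C)[C@H]1COC(C)(C)O1
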